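Numbering used throughout (working numbering of the spiro[5.5]undecane, not necessarily lowest-locant): ring A = C1 (carries the exocyclic CH2), C2, C3, C4, C5 (CMe2), C6 (spiro atom); ring B = C6, C7, C8, C9, C10, C11. Octalin intermediates are numbered as in the name of compound 9.

## Analysis of the target

The target is a spiro[5.5]undecane whose rings share C6. Ring A carries the methylene on C1, a secondary hydroxyl on C3, a secondary bromide on C4 and the gem-dimethyl group on C5. Ring B carries a tertiary hydroxyl and a chloromethyl group on C9 and a ketone on C10.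

There are four stereocentres, (3S,4R,6R,9S) in this numbering. The C3 hydroxyl and C4 bromide are cis and lie on the ring A face that holds C11. C6 is stereogenic only because the two arms of ring B differ (C7–C8 against C11–C10=O). The C9 hydroxyl lies on the ring B face of the C5 arm, so with the CMe2 arm equatorial on ring B it is axial and the chloromethyl group equatorial.

The rings communicate only through the spiro atom, which presents two CH2 groups to ring A. Substrate control therefore cannot relay configuration between ring A and ring B, and each ring needs its own chiral reagent.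

Sensitive groups:
- the α-hydroxy ketone with a β-chlorine (epoxide closure and ketol shift under base);
- the neopentyl bromide at C4 (no SN2 access, prone to elimination and 1,2-shifts on ionisation);
- the C1 methylene, which is β,γ to any C3 carbonyl and would compete for electrophilic halogen or peracid.

The hard points are the adjacent fully substituted carbons C5 and C6, a bromine that can reach C4 only as an electrophile or by migration, and the choice between the enantiotopic methylenes of ring B.

The strategy rests on one feature: C6 carries the methylene-bearing C1 and stands para to C9 in ring B. This is a 4-(alk-1-en-2-yl)cyclohexanone, the pattern left by a [3,3] shift of a 1-vinylcyclohex-3-en-1-olate whose ring alkene is the ring-fusion alkene of an octalin.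

## Retrosynthetic reasoning

**26 to 25 and 24.** The C3 carbinol is traced to the C3 ketone of diketone 25. A C3 ketone with an equatorial C4 bromide is reduced from the equatorial side, which gives the cis-bromohydrin, and the same oxidation that makes this ketone can also create the C10 ketone. Both carbonyls of 25 therefore come from triol 24, and 24 from silyl ether 23 by desilylation. The forward reduction must touch only the C3 carbonyl.

**23 to 21, 20 and 19 (C4–Br and C3–O).** Bromine cannot be put on the neopentyl C4 by substitution. A C3 ketone would enolise toward the allylic C2, not toward C4. The C4 ketone 19, in contrast, can enolise only toward C3. Bromine is therefore brought in at C3 under catalyst control (20), the ketone is reduced to the trans alcohol 21, and the bromine is moved to C4 through a bromonium ion that water opens at C3 (23). The C3 configuration set by the catalyst becomes the C4 configuration of the target.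

**19 to 18, 17 and 15 (C9 carbinol and chloromethyl group).** The CH2–Cl bond is cut back to the spiro-epoxide 17, and the epoxide CH2 to a methylene transfer onto the C9 ketone of 15. Equatorial delivery on the ring B chair that keeps the CMe2 arm equatorial gives the required C9 configuration. The ring A ketal is kept until chloride has opened the epoxide, because the epoxide would not survive the ketal hydrolysis.

**15 to 12 (desymmetrisation of ring B).** The C10 oxygen is removed to reach the achiral ketone 12. Forward, an amino-acid-catalysed α-aminoxylation chooses C10 over C8 and so makes C6 a stereocentre. The temporary C10 carbinol is later oxidised to the target ketone.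

**12 to 9 (key disconnection, C6–C7).** Cutting C6–C7 and reconnecting C9 to the methylene carbon gives the vinyl carbinol 9. This cut places the crowded bond at the quaternary centre in a concerted step with no stereochemical demand, starting from a flat, fused precursor. A cut at C6–C11 or inside ring A would need an intermolecular alkylation between two fully substituted carbons.

**9 to 7, 6, 5, 3 and 1.** The vinyl group comes from vinylmagnesium bromide 8 and the β,γ-unsaturated ketone 7. Ketone 7 comes from Birch reduction of the anisole 5 and mild hydrolysis of enol ether 6. Anisole 5 comes from tetralone 1 by double methylation with 2 at the benzylic α-carbon (3) and ketalisation with 4.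

## Alternatives that were turned down

**Alternative 1:** ring B is cut at C9–C10. A keto aldehyde A1, with both arms already on a quaternary C6 of a vinylogous ester, is closed by a chiral triazolium-derived carbene. The acyl anion equivalent of the C10 aldehyde adds to the C9 ketone and gives the spiro α-hydroxy ketone A2.
- For: the complete ketol of ring B is made in one catalytic asymmetric step, where the chosen route needs steps 7 to 11 and an oxidation. Ring A also arrives with its oxygen on C3, where the target has it. On both points this alternative is stronger.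
- Against: C6 must already be an enantioenriched quaternary centre next to CMe2 with two different enolisable arms. The carbene must then set C9 across the forming ring relative to C6. The protected CH2O group must still become CH2Cl next to a tertiary carbinol, and ring A still needs methylenation of a hindered carbonyl and the bromohydrin.
- In exchange, the chosen strategy makes the quaternary carbon without any stereochemical requirement and defers all stereochemistry to reagent-controlled steps on a rigid spirocycle.

**Alternative 2:** the C1–C6 bond is cut and ring B is taken back to a bicyclo[3.1.0]hexane. Oxidation of the silyloxycyclopropane A3 with Mn(pic)3 (trivalent manganese) opens the internal cyclopropane bond to the ring B ketone. The tertiary C6 radical then closes 6-exo-dig onto the alkyne, and 1,4-cyclohexadiene reduces the vinyl radical to the methylene of A4.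
- For: it is convergent, C3, C4 and C9 are in place before the key step, and the spiro atom, the C10 ketone and the methylene appear together. On convergence and on end-game length it is stronger.
- Against: the C6 configuration has to come from two remote biases (the tether and C9) that need not agree. A hindered tertiary radical must cyclise faster than it is reduced. The secondary bromide is exposed to radical chain conditions. The open-chain precursor with three stereocentres is long to make.
- In exchange, the chosen strategy has a key step with no chemoselectivity or stereoselectivity problem and a six-step entry from a commercial tetralone.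

**Alternative 3:** ring A is cut at C2–C3. The α-bromo aldehyde A5 is activated with Me2AlCl and attacked by the terminal carbon of the isopropenyl group on C6 in a type 2 carbonyl–ene reaction. This forms C2–C3, the C3 carbinol and the exocyclic methylene of A6 in one step.
- For: the whole of ring A, including the cis-bromohydrin, is made in a single step from an aldehyde whose α-bromination is well precedented. This is the part that costs the chosen route six steps and its most delicate chemistry, so here the alternative is clearly stronger.
- Against: the α-bromo aldehyde next to a quaternary carbon is fragile toward the Lewis acid. The C3/C4 relationship depends on an uncertain conformational preference of bromine in the ene transition state. The bond between the two fully substituted carbons C5 and C6 still has to be made by other means. Ring B in A6 is still symmetric and needs the same desymmetrisation.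
- In exchange, the chosen strategy solves the C5–C6 congestion by the sigmatropic step itself.

Key step: step 6

Assumptions:
- In step 7 the electrophile is taken to enter C10 on the ring B face away from the axial C1 arm, so natural L-proline is written. If the face preference were the reverse, D-proline would oxidise the same methylene and give the C10 epimer, which converges once C10 becomes a ketone.
- The enantiomer of the bromination catalyst in step 13 is chosen so that the (3S) bromide forms.

## Route

Step 1
Reactants: 1 6-methoxy-3,4-dihydronaphthalen-2(1H)-one (6-methoxy-2-tetralone); 2 iodomethane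
Product: 3 6-methoxy-1,1-dimethyl-3,4-dihydronaphthalen-2(1H)-one
Conditions: NaH (2.2 equiv), MeI (2.5 equiv), THF, 0 °C to rt
Reagents that add atoms: iodomethane 2, CI
Why: Enolate C-alkylation; C1 is benzylic and α to the ketone, so both methyl groups go there, and the reaction stops once C1 is quaternary.

Step 2
Reactants: 3 6-methoxy-1,1-dimethyl-3,4-dihydronaphthalen-2(1H)-one; 4 ethylene glycol
Product: 5 6-methoxy-1,1-dimethyl-3,4-dihydronaphthalen-2(1H)-one ethylene ketal
Conditions: HOCH2CH2OH, TsOH (cat.), benzene, reflux, Dean–Stark
Reagents that add atoms: ethylene glycol 4, OCCO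
Why: Acid-catalysed ketalisation with azeotropic removal of water; the dioxolane carries the carbonyl through the dissolving-metal, Grignard and KH steps.

Step 3
Reactants: 5 6-methoxy-1,1-dimethyl-3,4-dihydronaphthalen-2(1H)-one ethylene ketal
Product: 6 6,6-(ethylenedioxy)-2-methoxy-5,5-dimethyl-1,4,5,6,7,8-hexahydronaphthalene
Conditions: Li, NH3 (l), THF, t-BuOH, −78 to −33 °C; then NH4Cl
Reagents that add atoms: none
Why: Birch reduction of the anisole ring; the methoxy-bearing carbon and the two alkylated ring-fusion carbons stay sp2, giving the enol ether and the tetrasubstituted C4a=C8a alkene, and the dioxolane is inert.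

Step 4
Reactants: 6 6,6-(ethylenedioxy)-2-methoxy-5,5-dimethyl-1,4,5,6,7,8-hexahydronaphthalene
Product: 7 6,6-(ethylenedioxy)-5,5-dimethyl-3,4,5,6,7,8-hexahydronaphthalen-2(1H)-one
Conditions: (CO2H)2·2H2O, MeOH/H2O, rt
Reagents that add atoms: water, O
Why: Mild enol ether hydrolysis with a weak acid gives the β,γ-unsaturated ketone before the alkene can move into conjugation and without touching the hindered dioxolane.

Step 5
Reactants: 7 6,6-(ethylenedioxy)-5,5-dimethyl-3,4,5,6,7,8-hexahydronaphthalen-2(1H)-one; 8 vinylmagnesium bromide
Product: 9 racemic 2-ethenyl-6,6-(ethylenedioxy)-5,5-dimethyl-1,2,3,4,5,6,7,8-octahydronaphthalen-2-ol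
Conditions: CeCl3 (anhydrous, 1.5 equiv), CH2=CHMgBr, THF, −78 °C; then aq. NH4Cl
Reagents that add atoms: vinylmagnesium bromide 8, C=C[Mg]Br
Why: 1,2-Addition of a vinylcerium reagent, which suppresses enolisation of the easily deprotonated β,γ-unsaturated ketone; the carbinol stereocentre is formed as a racemate and is erased in the next step.

Step 6
Reactants: 9 racemic 2-ethenyl-6,6-(ethylenedioxy)-5,5-dimethyl-1,2,3,4,5,6,7,8-octahydronaphthalen-2-ol
Product: 12 4,4-(ethylenedioxy)-5,5-dimethyl-1-methylidenespiro[5.5]undecan-9-one, via potassium alkoxide 10 (not isolated), via potassium enolate 11 (not isolated)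
Conditions: KH (1.5 equiv), 18-crown-6 (1.5 equiv), THF, 0 to 66 °C; then aq. NH4Cl, −78 °C
Reagents that add atoms: none
Why: Proposed new method: deprotonation gives the crown-separated alkoxide 10, whose vinyl group, axial on C2 of a boat-like carbinol ring, lies over the p-lobe of C4a; a concerted [3,3] shift forms the bond from the vinyl terminus to C4a (C6–C7 of the spirocycle), breaks the allylic C1–C2 ring bond, leaves C1 as the methylene on C8a and delivers the charge as enolate 11, which is protonated to 12. The closest known reactions are anionic oxy-Cope rearrangements of cyclic and bicyclic 1,5-dien-3-olates through boat transition states and the degenerate thermal Cope rearrangement of 4-vinylcyclohexene; a 1-vinylcyclohex-3-en-1-olate set in an octalin has not been shown to follow this path. Ring B (C6 to C11) is closed by the sigmatropic shift itself through a bicyclo[2.2.2]octane-shaped transition state, not by an ionic cyclisation, while the old carbinol ring is opened. No stereocentre is formed, because 12 has a mirror plane through ring A, so racemic 9 converges on one achiral product. The step needs 3,3- and not 1,3-regiochemistry: the concerted geometry holds the vinyl terminus over C4a and away from C1, and enolate formation from a naked alkoxide should let the shift run below the temperature at which the alkoxide cleaves to an allyl anion and an enone. The main kinetic penalty is that the new quaternary carbon is built next to the gem-dimethyl carbon.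

Step 7
Reactants: 12 4,4-(ethylenedioxy)-5,5-dimethyl-1-methylidenespiro[5.5]undecan-9-one
Product: 13 (6R,10R)-10-(anilinooxy)-4,4-(ethylenedioxy)-5,5-dimethyl-1-methylidenespiro[5.5]undecan-9-one (C10 oxygen trans to the C1 arm on ring B)
Conditions: L-proline (30 mol %), PhNO (1.0 equiv, slow addition), DMF, 0 °C
Reagents that add atoms: nitrosobenzene, O=Nc1ccccc1
Why: Proline-enamine α-aminoxylation (O-selective nitroso aldol reaction), a known desymmetrisation of 4,4-disubstituted cyclohexanones. L-Proline fixes the oxygenated carbon as (R), and entry anti to the axial C1 arm of the ring B chair (CMe2 arm equatorial) makes C10 and not C8 the reacting carbon, which sets C6 as (R); the minor diastereomer is removed by chromatography.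

Step 8
Reactants: 13 (6R,10R)-10-(anilinooxy)-4,4-(ethylenedioxy)-5,5-dimethyl-1-methylidenespiro[5.5]undecan-9-one
Product: 14 (6R,10R)-4,4-(ethylenedioxy)-10-hydroxy-5,5-dimethyl-1-methylidenespiro[5.5]undecan-9-one
Conditions: CuSO4·5H2O (30 mol %), MeOH, 0 °C
Reagents that add atoms: none
Why: CuSO4-catalysed N–O cleavage of the anilinooxy group frees the α-hydroxy ketone without reducing the ketone or the alkene.

Step 9
Reactants: 14 (6R,10R)-4,4-(ethylenedioxy)-10-hydroxy-5,5-dimethyl-1-methylidenespiro[5.5]undecan-9-one
Product: 15 (6R,10R)-10-(tert-butyldimethylsilyloxy)-4,4-(ethylenedioxy)-5,5-dimethyl-1-methylidenespiro[5.5]undecan-9-one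
Conditions: TBSCl, imidazole, DMF, rt
Reagents that add atoms: tert-butyldimethylsilyl chloride, CC(C)(C)[Si](C)(C)Cl
Why: Silyl ether formation; the hydroxyl is masked before the basic ylide step, and a secondary TBS ether outlives the later ketal hydrolysis.

Step 10
Reactants: 15 (6R,10R)-10-(tert-butyldimethylsilyloxy)-4,4-(ethylenedioxy)-5,5-dimethyl-1-methylidenespiro[5.5]undecan-9-one; 16 trimethylsulfoxonium iodide
Product: 17 (6R,9R,10R)-10-(tert-butyldimethylsilyloxy)-4,4-(ethylenedioxy)-5,5-dimethyl-1-methylidenespiro[5.5]undecane-9-spiro-2'-oxirane (epoxide oxygen on the ring B face of the C5 arm, cis to the C10 oxygen)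
Conditions: Me3S(O)I, NaH, DMSO, rt to 50 °C
Reagents that add atoms: trimethylsulfoxonium iodide 16, C[S+](C)(C)=O.[I-]
Why: Corey–Chaykovsky epoxidation with dimethylsulfoxonium methylide; betaine formation is reversible, so the new C–C bond ends equatorial on the chair that keeps the CMe2 arm equatorial. This puts the epoxide oxygen axial, on the face of the C5 arm, which is the C9 configuration of the target.

Step 11
Reactants: 17 (6R,9R,10R)-10-(tert-butyldimethylsilyloxy)-4,4-(ethylenedioxy)-5,5-dimethyl-1-methylidenespiro[5.5]undecane-9-spiro-2'-oxirane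
Product: 18 (6R,9S,10R)-10-(tert-butyldimethylsilyloxy)-9-(chloromethyl)-4,4-(ethylenedioxy)-5,5-dimethyl-1-methylidenespiro[5.5]undecan-9-ol
Conditions: LiCl (3 equiv), AcOH (3 equiv), THF, rt
Reagents that add atoms: lithium chloride, [Li+].[Cl-]
Why: Buffered SN2 opening of the 2,2-disubstituted epoxide by chloride at its CH2 terminus; the tertiary C9–O bond and its configuration are not touched.

Step 12
Reactants: 18 (6R,9S,10R)-10-(tert-butyldimethylsilyloxy)-9-(chloromethyl)-4,4-(ethylenedioxy)-5,5-dimethyl-1-methylidenespiro[5.5]undecan-9-ol
Product: 19 (6R,9S,10R)-10-(tert-butyldimethylsilyloxy)-9-(chloromethyl)-9-hydroxy-5,5-dimethyl-1-methylidenespiro[5.5]undecan-4-one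
Conditions: PPTS (cat.), acetone/H2O, 55 °C
Reagents that add atoms: water, O
Why: Acid-catalysed hydrolysis of the strained dioxolane next to CMe2; PPTS is mild enough for the silyl ether, the chlorohydrin and the exocyclic alkene.

Step 13
Reactants: 19 (6R,9S,10R)-10-(tert-butyldimethylsilyloxy)-9-(chloromethyl)-9-hydroxy-5,5-dimethyl-1-methylidenespiro[5.5]undecan-4-one
Product: 20 (3S,6R,9S,10R)-3-bromo-10-(tert-butyldimethylsilyloxy)-9-(chloromethyl)-9-hydroxy-5,5-dimethyl-1-methylidenespiro[5.5]undecan-4-one
Conditions: trans-4,5-diphenylimidazolidine (20 mol %) of the handedness that gives 20, PhCO2H (20 mol %), 4,4-dibromo-2,6-di-tert-butylcyclohexa-2,5-dien-1-one (1.1 equiv), THF, −30 °C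
Reagents that add atoms: 4,4-dibromo-2,6-di-tert-butylcyclohexa-2,5-dien-1-one, CC(C)(C)C1=CC(Br)(Br)C=C(C(C)(C)C)C1=O
Why: Enamine-catalysed enantioselective α-bromination of a cyclic ketone with a soft Br+ donor that spares the alkene. The ketone can form an enamine only toward C3 because C5 is quaternary, and the catalyst, not the remote ring B, decides the face and sets C3 as (S).

Step 14
Reactants: 20 (3S,6R,9S,10R)-3-bromo-10-(tert-butyldimethylsilyloxy)-9-(chloromethyl)-9-hydroxy-5,5-dimethyl-1-methylidenespiro[5.5]undecan-4-one
Product: 21 (3S,4S,6R,9S,10R)-3-bromo-10-(tert-butyldimethylsilyloxy)-9-(chloromethyl)-5,5-dimethyl-1-methylidenespiro[5.5]undecane-4,9-diol (C3 bromide and C4 hydroxyl trans)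
Conditions: (S)-2-methyl-CBS-oxazaborolidine (20 mol %), catecholborane (2.5 equiv), toluene, −78 to −40 °C
Reagents that add atoms: none
Why: CBS reduction; the ketone binds the oxazaborolidine anti to the quaternary C5 side, so the (S) catalyst delivers hydride to the face that gives the (4S) alcohol trans to bromine, under reagent control. Catecholborane does not hydroborate the alkene at this temperature.

Step 15
Reactants: 21 (3S,4S,6R,9S,10R)-3-bromo-10-(tert-butyldimethylsilyloxy)-9-(chloromethyl)-5,5-dimethyl-1-methylidenespiro[5.5]undecane-4,9-diol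
Product: 23 (3R,4R,6R,9S,10R)-4-bromo-10-(tert-butyldimethylsilyloxy)-9-(chloromethyl)-5,5-dimethyl-1-methylidenespiro[5.5]undecane-3,9-diol (C3 hydroxyl and C4 bromide trans), via C4 triflate 22 (not isolated)
Conditions: Tf2O (1.2 equiv), 2,6-di-tert-butyl-4-methylpyridine, CH2Cl2, −78 to −30 °C; then THF/H2O, NaHCO3, 0 °C to rt
Reagents that add atoms: water, O; trifluoromethanesulfonic anhydride, O=S(=O)(OS(=O)(=O)C(F)(F)F)C(F)(F)F (its atoms stay only in 22)
Why: Solvolysis of a trans-2-bromoalkyl sulfonate with neighbouring-group participation: in the diaxial conformer bromine displaces the antiperiplanar triflate to give a bromonium ion on the face the bromine already occupied, and water opens it at the less hindered C3 (C4 is neopentyl). Bromine thus ends on C4 with (R) configuration and the hydroxyl on C3 trans to it; the β-bromine also slows unassisted ionisation. The axial tertiary C9 hydroxyl, flanked by CH2Cl and the silyloxy group, should not be triflated at low temperature.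

Step 16
Reactants: 23 (3R,4R,6R,9S,10R)-4-bromo-10-(tert-butyldimethylsilyloxy)-9-(chloromethyl)-5,5-dimethyl-1-methylidenespiro[5.5]undecane-3,9-diol
Product: 24 (3R,4R,6R,9S,10R)-4-bromo-9-(chloromethyl)-5,5-dimethyl-1-methylidenespiro[5.5]undecane-3,9,10-triol
Conditions: HF·pyridine, THF/pyridine, 0 °C to rt
Reagents that add atoms: none
Why: Fluoride cleavage of the silyl ether under acidic, non-basic conditions, so that neither halohydrin closes to an epoxide.

Step 17
Reactants: 24 (3R,4R,6R,9S,10R)-4-bromo-9-(chloromethyl)-5,5-dimethyl-1-methylidenespiro[5.5]undecane-3,9,10-triol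
Product: 25 (4R,6R,9S)-4-bromo-9-(chloromethyl)-9-hydroxy-5,5-dimethyl-1-methylidenespiro[5.5]undecane-3,10-dione
Conditions: Dess–Martin periodinane (3 equiv), NaHCO3, CH2Cl2, 0 °C to rt
Reagents that add atoms: none
Why: Dess–Martin oxidation of both secondary alcohols in one operation; the tertiary C9 alcohol cannot be oxidised, and the buffered neutral medium keeps the C1 methylene out of conjugation with the new C3 ketone and C4 unepimerised.

Step 18
Reactants: 25 (4R,6R,9S)-4-bromo-9-(chloromethyl)-9-hydroxy-5,5-dimethyl-1-methylidenespiro[5.5]undecane-3,10-dione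
Product: 26 (3S,4R,6R,9S)-4-bromo-9-(chloromethyl)-3,9-dihydroxy-5,5-dimethyl-1-methylidenespiro[5.5]undecan-10-one (target)
Conditions: LiBH(s-Bu)3 (1.05 equiv), THF, −78 °C; then aq. NH4Cl
Reagents that add atoms: none
Why: Chemoselective and diastereoselective hydride reduction: the C3 ketone is activated by the α-bromine and open to equatorial attack, whereas the C10 ketone lies between the fully substituted C9 and the neopentyl C11 under the axial C1 arm. The bulky hydride enters C3 equatorially (axial entry is blocked by the syn-axial C5 methyl) and gives the axial (3S) alcohol cis to the equatorial bromine.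

## Compound list

1 | 6-methoxy-3,4-dihydronaphthalen-2(1H)-one | COc1ccc2c(c1)CCC(=O)C2 | starting material
2 | iodomethane | CI | starting material
3 | 6-methoxy-1,1-dimethyl-3,4-dihydronaphthalen-2(1H)-one | COc1ccc2c(c1)CCC(=O)C2(C)C | intermediate
4 | ethylene glycol | OCCO | starting material
5 | 6-methoxy-1,1-dimethyl-3,4-dihydronaphthalen-2(1H)-one ethylene ketal | COc1ccc2c(c1)CCC3(OCCO3)C2(C)C | intermediate
6 | 6,6-(ethylenedioxy)-2-methoxy-5,5-dimethyl-1,4,5,6,7,8-hexahydronaphthalene | COC1=CCC2=C(C1)CCC3(OCCO3)C2(C)C | intermediate
7 | 6,6-(ethylenedioxy)-5,5-dimethyl-3,4,5,6,7,8-hexahydronaphthalen-2(1H)-one | O=C1CCC2=C(C1)CCC3(OCCO3)C2(C)C | intermediate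
8 | vinylmagnesium bromide | C=C[Mg]Br | starting material
9 | racemic 2-ethenyl-6,6-(ethylenedioxy)-5,5-dimethyl-1,2,3,4,5,6,7,8-octahydronaphthalen-2-ol | C=CC1(O)CCC2=C(C1)CCC3(OCCO3)C2(C)C | intermediate
10 | potassium alkoxide of 9 (formed in situ) | C=CC1([O-])CCC2=C(C1)CCC3(OCCO3)C2(C)C.[K+] | intermediate
11 | potassium C8=C9 enolate of 12 (formed in situ) | C=C1CCC2(OCCO2)C(C)(C)C13CC=C([O-])CC3.[K+] | intermediate
12 | 4,4-(ethylenedioxy)-5,5-dimethyl-1-methylidenespiro[5.5]undecan-9-one (achiral) | C=C1CCC2(OCCO2)C(C)(C)C13CCC(=O)CC3 | intermediate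
13 | (6R,10R)-10-(anilinooxy)-4,4-(ethylenedioxy)-5,5-dimethyl-1-methylidenespiro[5.5]undecan-9-one | C=C1CCC2(OCCO2)C(C)(C)[C@@]13CCC(=O)[C@H](ONc4ccccc4)C3 | intermediate
14 | (6R,10R)-4,4-(ethylenedioxy)-10-hydroxy-5,5-dimethyl-1-methylidenespiro[5.5]undecan-9-one | C=C1CCC2(OCCO2)C(C)(C)[C@@]13CCC(=O)[C@H](O)C3 | intermediate
15 | (6R,10R)-10-(tert-butyldimethylsilyloxy)-4,4-(ethylenedioxy)-5,5-dimethyl-1-methylidenespiro[5.5]undecan-9-one | C=C1CCC2(OCCO2)C(C)(C)[C@@]13CCC(=O)[C@H](O[Si](C)(C)C(C)(C)C)C3 | intermediate
16 | trimethylsulfoxonium iodide | C[S+](C)(C)=O.[I-] | starting material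
17 | (6R,9R,10R)-10-(tert-butyldimethylsilyloxy)-4,4-(ethylenedioxy)-5,5-dimethyl-1-methylidenespiro[5.5]undecane-9-spiro-2'-oxirane | C=C1CCC2(OCCO2)C(C)(C)[C@@]13CC[C@@]4(CO4)[C@H](O[Si](C)(C)C(C)(C)C)C3 | intermediate
18 | (6R,9S,10R)-10-(tert-butyldimethylsilyloxy)-9-(chloromethyl)-4,4-(ethylenedioxy)-5,5-dimethyl-1-methylidenespiro[5.5]undecan-9-ol | C=C1CCC2(OCCO2)C(C)(C)[C@@]13CC[C@@](O)(CCl)[C@H](O[Si](C)(C)C(C)(C)C)C3 | intermediate
19 | (6R,9S,10R)-10-(tert-butyldimethylsilyloxy)-9-(chloromethyl)-9-hydroxy-5,5-dimethyl-1-methylidenespiro[5.5]undecan-4-one | C=C1CCC(=O)C(C)(C)[C@@]12CC[C@@](O)(CCl)[C@H](O[Si](C)(C)C(C)(C)C)C2 | intermediate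
20 | (3S,6R,9S,10R)-3-bromo-10-(tert-butyldimethylsilyloxy)-9-(chloromethyl)-9-hydroxy-5,5-dimethyl-1-methylidenespiro[5.5]undecan-4-one | C=C1C[C@H](Br)C(=O)C(C)(C)[C@@]12CC[C@@](O)(CCl)[C@H](O[Si](C)(C)C(C)(C)C)C2 | intermediate
21 | (3S,4S,6R,9S,10R)-3-bromo-10-(tert-butyldimethylsilyloxy)-9-(chloromethyl)-5,5-dimethyl-1-methylidenespiro[5.5]undecane-4,9-diol | C=C1C[C@H](Br)[C@@H](O)C(C)(C)[C@@]12CC[C@@](O)(CCl)[C@H](O[Si](C)(C)C(C)(C)C)C2 | intermediate
22 | C4 trifluoromethanesulfonate of 21 (formed in situ) | C=C1C[C@H](Br)[C@@H](OS(=O)(=O)C(F)(F)F)C(C)(C)[C@@]12CC[C@@](O)(CCl)[C@H](O[Si](C)(C)C(C)(C)C)C2 | intermediate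
23 | (3R,4R,6R,9S,10R)-4-bromo-10-(tert-butyldimethylsilyloxy)-9-(chloromethyl)-5,5-dimethyl-1-methylidenespiro[5.5]undecane-3,9-diol | C=C1C[C@@H](O)[C@H](Br)C(C)(C)[C@@]12CC[C@@](O)(CCl)[C@H](O[Si](C)(C)C(C)(C)C)C2 | intermediate
24 | (3R,4R,6R,9S,10R)-4-bromo-9-(chloromethyl)-5,5-dimethyl-1-methylidenespiro[5.5]undecane-3,9,10-triol | C=C1C[C@@H](O)[C@H](Br)C(C)(C)[C@@]12CC[C@@](O)(CCl)[C@H](O)C2 | intermediate
25 | (4R,6R,9S)-4-bromo-9-(chloromethyl)-9-hydroxy-5,5-dimethyl-1-methylidenespiro[5.5]undecane-3,10-dione | C=C1CC(=O)[C@H](Br)C(C)(C)[C@@]12CC[C@@](O)(CCl)C(=O)C2 | intermediate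
26 | (3S,4R,6R,9S)-4-bromo-9-(chloromethyl)-3,9-dihydroxy-5,5-dimethyl-1-methylidenespiro[5.5]undecan-10-one | C=C1C[C@H](O)[C@H](Br)C(C)(C)[C@@]12CC[C@@](O)(CCl)C(=O)C2 | target

## Step count and least certain steps

Total step count: 18. Longest linear sequence: 18 steps (1 to 26).

**Step 6 (key step).** The alkoxide may cleave heterolytically into an allyl anion and a vinyl ketone, which then recombine at the unhindered CH2 terminus. This is a formal 1,3-shift and gives a ring-expanded cyclooctenone. Alternatively, the shift may not start at all because the accepting carbon C4a is flanked by the gem-dimethyl group.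
Fallback, by known chemistry, setting out from ethylene glycol 4 and rejoining at 12: commercial 2,2-dimethylcyclohexane-1,3-dione F1 is mono-ketalised with 4 (TsOH, benzene) to 6,6-dimethyl-1,4-dioxaspiro[4.5]decan-7-one F2. Wittig methylenation (Ph3PCH3Br, KOt-Bu, toluene, reflux) gives the methylidene ketal F3. Allylic oxidation (SeO2 cat., t-BuOOH) gives the allylic alcohol F4, and Dess–Martin oxidation gives the α-methylene ketone F5. A thermal Diels–Alder reaction of F5 with 2-(trimethylsilyloxy)buta-1,3-diene closes ring B with para regiochemistry and gives the spiro silyl enol ether F6. The hindered C1 ketone of F6 is methylenated (Ph3PCH3Br, NaN(SiMe3)2, THF, reflux) to F7, and K2CO3/MeOH releases the C9 ketone, which is 12.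

**Step 10.** The α-silyloxy substituent may override the equatorial preference of the ylide, which would give poor facial selectivity at C9. The basic medium may also enolise the ketone or move the silyl group.
Fallback, setting out from 14 and rejoining at 17: the free α-hydroxy ketone 14 is methylenated with excess Ph3P=CH2 to the allylic alcohol F8. Hydroxyl-directed epoxidation (VO(acac)2 cat., t-BuOOH, CH2Cl2) puts the epoxide oxygen syn to the C10 hydroxyl and touches only the allylic alkene, giving epoxy alcohol F9. Silylation (TBSCl, imidazole) gives 17. The C9 configuration is then controlled by the C10 carbinol instead of by ring conformation.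

**Step 13.** Enamine formation at a ketone whose other α-carbon is quaternary may be too slow. The result would be no conversion, or an uncatalysed background bromination without facial control.
Fallback, setting out from 19 and rejoining at 21: soft enolisation (TMSOTf, Et3N, CH2Cl2) gives the bis-silylated enol ether F10. NBS, followed by a mild acidic work-up, gives 20 together with its (3R) epimer F11. Reduction of the mixture under the conditions of step 14 sets C4 as (S) in both, giving 21 and the cis-bromohydrin F12. These differ in relative configuration within ring A and separate by chromatography. F12 is returned to F11 by Dess–Martin oxidation and re-equilibrated at C3 with a trace of HBr. The stereodetermining event is thereby moved from the bromination to the reduction.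

**Step 14.** Reagent control may be mismatched with the substrate's own preference for equatorial hydride entry, and the hindered, electron-poor ketone may coordinate the catalyst only slowly. Either would lead to low conversion or erosion of the trans selectivity.

**Step 15.** Ionisation may occur from the diequatorial conformer without bromine participation. The C5–C6 bond or a C5 methyl group would then migrate to the neopentyl cation, causing ring contraction or a 1,2-shift. Other risks are triflation of the tertiary C9 hydroxyl and water attack at C4, which returns unrearranged 21.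
Fallback, setting out from 21 and rejoining at 23: a Mitsunobu reaction (PPh3, DIAD, PhCO2H, toluene) activates only the secondary alcohol. The oxyphosphonium group leaves with bromine participation and benzoate opens the bromonium ion at C3, giving the rearranged benzoate F13. DIBAL-H (CH2Cl2, −78 °C) then removes the ester without base and gives 23.

**Step 18.** The reduction may not stop at C3, so that the C10 ketone is also reduced. The hydride may also attack bromine and cause reductive loss of the halogen.
Fallback, setting out from 23 and rejoining at 26: 23 is oxidised with Dess–Martin periodinane to the C3 ketone F14, in which C10 is still a silyl ether. LiBH(s-Bu)3 gives the cis-bromohydrin F15 with no competing carbonyl present. The C3 hydroxyl is protected as its 4-methoxybenzyl ether F16 (4-methoxybenzyl trichloroacetimidate, acid cat.). HF·pyridine frees the C10 alcohol F17, Dess–Martin oxidation gives the ketone F18, and DDQ (CH2Cl2/H2O) removes the benzyl ether to give 26.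

## Further compounds

F1 | step 6 | 2,2-dimethylcyclohexane-1,3-dione (commercial) | O=C1CCCC(=O)C1(C)C
F2 | step 6 | 6,6-dimethyl-1,4-dioxaspiro[4.5]decan-7-one | O=C1CCCC2(OCCO2)C1(C)C
F3 | step 6 | 6,6-dimethyl-7-methylidene-1,4-dioxaspiro[4.5]decane | C=C1CCCC2(OCCO2)C1(C)C
F4 | step 6 | 6,6-dimethyl-7-methylidene-1,4-dioxaspiro[4.5]decan-8-ol | C=C1C(O)CCC2(OCCO2)C1(C)C
F5 | step 6 | 6,6-dimethyl-7-methylidene-1,4-dioxaspiro[4.5]decan-8-one | C=C1C(=O)CCC2(OCCO2)C1(C)C
F6 | step 6 | 4,4-(ethylenedioxy)-5,5-dimethyl-9-(trimethylsilyloxy)spiro[5.5]undec-9-en-1-one | O=C1CCC2(OCCO2)C(C)(C)C13CCC(O[Si](C)(C)C)=CC3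
F7 | step 6 | 4,4-(ethylenedioxy)-5,5-dimethyl-1-methylidene-9-(trimethylsilyloxy)spiro[5.5]undec-9-ene | C=C1CCC2(OCCO2)C(C)(C)C13CCC(O[Si](C)(C)C)=CC3
F8 | step 10 | (6R,10R)-4,4-(ethylenedioxy)-5,5-dimethyl-1,9-dimethylidenespiro[5.5]undecan-10-ol | C=C1CCC2(OCCO2)C(C)(C)[C@@]13CCC(=C)[C@H](O)C3
F9 | step 10 | (6R,9R,10R)-4,4-(ethylenedioxy)-5,5-dimethyl-1-methylidenespiro[5.5]undecane-9-spiro-2'-oxiran-10-ol | C=C1CCC2(OCCO2)C(C)(C)[C@@]13CC[C@@]4(CO4)[C@H](O)C3
F10 | step 13 | C3=C4 trimethylsilyl enol ether of 19 with the C9 hydroxyl also trimethylsilylated | C=C1CC=C(O[Si](C)(C)C)C(C)(C)[C@@]12CC[C@@](O[Si](C)(C)C)(CCl)[C@H](O[Si](C)(C)C(C)(C)C)C2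
F11 | step 13 | (3R,6R,9S,10R)-3-bromo-10-(tert-butyldimethylsilyloxy)-9-(chloromethyl)-9-hydroxy-5,5-dimethyl-1-methylidenespiro[5.5]undecan-4-one | C=C1C[C@@H](Br)C(=O)C(C)(C)[C@@]12CC[C@@](O)(CCl)[C@H](O[Si](C)(C)C(C)(C)C)C2
F12 | step 13 | (3R,4S,6R,9S,10R)-3-bromo-10-(tert-butyldimethylsilyloxy)-9-(chloromethyl)-5,5-dimethyl-1-methylidenespiro[5.5]undecane-4,9-diol (cis-bromohydrin) | C=C1C[C@@H](Br)[C@@H](O)C(C)(C)[C@@]12CC[C@@](O)(CCl)[C@H](O[Si](C)(C)C(C)(C)C)C2
F13 | step 15 | C3 benzoate of 23 | C=C1C[C@@H](OC(=O)c3ccccc3)[C@H](Br)C(C)(C)[C@@]12CC[C@@](O)(CCl)[C@H](O[Si](C)(C)C(C)(C)C)C2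
F14 | step 18 | (4R,6R,9S,10R)-4-bromo-10-(tert-butyldimethylsilyloxy)-9-(chloromethyl)-9-hydroxy-5,5-dimethyl-1-methylidenespiro[5.5]undecan-3-one | C=C1CC(=O)[C@H](Br)C(C)(C)[C@@]12CC[C@@](O)(CCl)[C@H](O[Si](C)(C)C(C)(C)C)C2
F15 | step 18 | (3S,4R,6R,9S,10R)-4-bromo-10-(tert-butyldimethylsilyloxy)-9-(chloromethyl)-5,5-dimethyl-1-methylidenespiro[5.5]undecane-3,9-diol | C=C1C[C@H](O)[C@H](Br)C(C)(C)[C@@]12CC[C@@](O)(CCl)[C@H](O[Si](C)(C)C(C)(C)C)C2
F16 | step 18 | C3 4-methoxybenzyl ether of F15 | C=C1C[C@H](OCc3ccc(OC)cc3)[C@H](Br)C(C)(C)[C@@]12CC[C@@](O)(CCl)[C@H](O[Si](C)(C)C(C)(C)C)C2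
F17 | step 18 | (3S,4R,6R,9S,10R)-4-bromo-9-(chloromethyl)-3-(4-methoxybenzyloxy)-5,5-dimethyl-1-methylidenespiro[5.5]undecane-9,10-diol | C=C1C[C@H](OCc3ccc(OC)cc3)[C@H](Br)C(C)(C)[C@@]12CC[C@@](O)(CCl)[C@H](O)C2
F18 | step 18 | (3S,4R,6R,9S)-4-bromo-9-(chloromethyl)-9-hydroxy-3-(4-methoxybenzyloxy)-5,5-dimethyl-1-methylidenespiro[5.5]undecan-10-one | C=C1C[C@H](OCc3ccc(OC)cc3)[C@H](Br)C(C)(C)[C@@]12CC[C@@](O)(CCl)C(=O)C2
A1 | alternative 1 | 2-{1-[4-(4-methoxybenzyloxy)-3-oxobutyl]-6,6-dimethyl-4-(2-methylpropoxy)-2-oxocyclohex-3-en-1-yl}acetaldehyde (keto aldehyde precursor) | CC(C)COC1=CC(=O)[C@](CC=O)(CCC(=O)COCc2ccc(OC)cc2)C(C)(C)C1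
A2 | alternative 1 | 9-hydroxy-9-[(4-methoxybenzyloxy)methyl]-5,5-dimethyl-3-(2-methylpropoxy)spiro[5.5]undec-2-ene-1,10-dione | CC(C)COC1=CC(=O)[C@]2(CC[C@@](O)(COCc3ccc(OC)cc3)C(=O)C2)C(C)(C)C1
A3 | alternative 2 | 1-(trimethylsilyloxy)bicyclo[3.1.0]hexane carrying the 3-bromo-4-(tert-butyldimethylsilyloxy)-2-methylhept-6-yn-2-yl chain on C5 and the spiro acetonide on C2 | C#CC[C@H](O[Si](C)(C)C(C)(C)C)[C@H](Br)C(C)(C)C12CC[C@@]3(COC(C)(C)O3)C1(O[Si](C)(C)C)C2
A4 | alternative 2 | spiro ketone with the C3 silyl ether, C4 bromide, C1 methylene and the C9 diol as acetonide | C=C1C[C@H](O[Si](C)(C)C(C)(C)C)[C@H](Br)C(C)(C)[C@@]12CC[C@@]3(COC(C)(C)O3)C(=O)C2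
A5 | alternative 3 | 2-bromo-3-methyl-3-[8-(prop-1-en-2-yl)-1,4-dioxaspiro[4.5]decan-8-yl]butanal | O=C[C@H](Br)C(C)(C)C1(C(C)=C)CCC2(CC1)OCCO2
A6 | alternative 3 | 4-bromo-5,5-dimethyl-1-methylidenespiro[5.5]undecan-3-ol with the C9 ketone as ethylene ketal | C=C1C[C@H](O)[C@H](Br)C(C)(C)C12CCC3(CC2)OCCO3
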